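The leftover of starting material in a stopped alder or oak flask is one minus the target fraction, because the catalyst charged is hardly any of the starting material charged. So I count in fractions of the charge and ask what fraction goes per minute.

| flask | starting material | second substrate | free catalyst | remark | time |
|---|---|---|---|---|---|
| summer | 0.10 mM | 0.40 mM | 0.40 µM | run made earlier |  |
| dusk | 0.15 mM | 0.40 mM | 0.40 µM | run made earlier |  |
| alder | 0.20 mM | 0.400 mM | 0.40 µM |  | 2.0 min |
| oak | 0.20 mM | 0.400 mM | 0.40 µM |  | 1.2 min |

1. the flask that ends with the higher amount of target, in percent of the starting material charged, or "neither" when 2 percentage points or less lies between them (alder / oak / neither)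
2. final target, as a percentage of the starting material charged, in alder
3. final target, as a percentage of the starting material charged, in oak

- what was read earlier has a scatter of 1 percentage point, one standard deviation
- steps under discussion: starting material + free catalyst <-> catalyst intermediate A; catalyst intermediate A -> free catalyst + target; second substrate + free catalyst <-> catalyst intermediate B; catalyst intermediate B -> free catalyst + second product

| run | time / s | target / % |
|---|---|---|
| summer | 10.0 | 3.7 |
| summer | 15.0 | 8.6 |
| summer | 25.0 | 11.3 |
| summer | 40.0 | 21.0 |
| summer | 80.0 | 43.8 |
| summer | 120 | 63.5 |
| dusk | 20.0 | 9.7 |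
| dusk | 40.0 | 20.5 |
| dusk | 60.0 | 31.3 |
| dusk | 80.0 | 41.3 |
| dusk | 90.0 | 47.9 |
| dusk | 120 | 62.5 |

(each reading ± 1 percentage point)

I read the two tables against each other first. At 40.0 s the summer run shows 21.0 % and the dusk run 20.5 %. At 120 s they show 63.5 % and 62.5 %, a gap of 1 percentage point against a scatter of 1 point, although dusk holds 1.50 times the starting material of summer. So, with second substrate and catalyst held, the fraction made by a given time does not visibly follow the charge.

Then I read down the summer column. A first-order decay carrying its 40.0 s reading forward to 120 s gives 50.7 %, but the reading is higher, at 63.5 %. The column runs nearly straight.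

From the two last readings I therefore take 0.315 min⁻¹, the fraction of the charge turned into target per minute at this catalyst charge, my charge clock. I also assume that it scales with the catalyst charged, which these runs cannot test. My reckoning gives 63.0 % for alder and 37.8 % for oak.

The forecast says 61 % (56 % to 65 %) for alder and 37 % (33 % to 40 %) for oak, so alder ends higher. It stands below mine, on the ground that “slightly more competition from the starting material should lower the percentages a little”.

Alder gives 60.0 % and oak 36.1 %, so alder ends higher, as forecast.

    starting material + free catalyst ⇌ catalyst intermediate A (K = 12000 L mol⁻¹, k = 1.70 × 10⁵ L mol⁻¹ s⁻¹)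
    catalyst intermediate A → free catalyst + target (k = 20.0 s⁻¹)
    second substrate + free catalyst ⇌ catalyst intermediate B (K = 19000 L mol⁻¹, k = 6.10 × 10⁵ L mol⁻¹ s⁻¹)
    catalyst intermediate B → free catalyst + second product (k = 8.40 s⁻¹)

Alder's result gives a clock of 0.300 min⁻¹ and oak's 0.301 min⁻¹, each slower than my 0.315 min⁻¹. A charge of free catalyst of 0.366 µM moves alder by 5 points, which on the low side would fall under the forecast's 56 %. The neighbouring flask is alder with a quarter of the catalyst, 1.0 × 10⁻⁴ mM. The clock scaled by that share gives 15.8 %. At 2.00 min that flask holds 15.0 % target, and catalyst intermediate B, the resting state, is its largest catalyst form, at 72.6 % of the catalyst charged.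

The numbers in the tables are simulated with made-up constants, noise included.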